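Readings and results are calculated from invented constants, noise included.

Monday's flask turned 0.113 M of its 0.200 M into product and then nearly stood, while Friday's flask, with twice the free catalyst, turned 0.197 M.

| setting | Monday's | Saturday's | Wednesday's | Friday's | Tuesday's |
|---|---|---|---|---|---|
| starting material | 0.200 M | 0.0800 M | 0.200 M | 0.200 M | 0.600 M |
| free catalyst | 0.00100 M | 0.00100 M | 0.00100 M | 0.00200 M | 3.30 × 10⁻⁴ M |
| product |  |  | 0.0600 M |  |  |
| time |  |  |  |  | 160 min |

| Monday's run: time / min | Monday's run: [starting material] / M | Saturday's run: time / min | Saturday's run: [starting material] / M | Wednesday's run: time / min | Wednesday's run: [starting material] / M | Friday's run: time / min | Friday's run: [starting material] / M |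
|---|---|---|---|---|---|---|---|
| 6.4 | 0.1752 | 6.4 | 0.0684 | 6.4 | 0.1747 | 6.4 | 0.1443 |
| 10 | 0.1656 | 10 | 0.0630 | 10 | 0.1623 | 10 | 0.1255 |
| 16 | 0.1480 | 16 | 0.0550 | 16 | 0.1493 | 16 | 0.0972 |
| 25 | 0.1337 | 25 | 0.0461 | 25 | 0.1346 | 25 | 0.0691 |
| 40 | 0.1175 | 40 | 0.0347 | 40 | 0.1177 | 40 | 0.0451 |
| 64 | 0.1023 | 64 | 0.0241 | 64 | 0.1010 | 64 | 0.0245 |
| 100 | 0.0898 | 100 | 0.0142 | 100 | 0.0886 | 100 | 0.0107 |
| 160 | 0.0867 | 160 | 0.0061 | 160 | 0.0852 | 160 | 0.0030 |

(readings scatter by 0.001 M)

- Overall: starting material -> product, with free catalyst as catalyst.
- Constant volume, constant temperature.
- Bound and free are read together.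
- An order is taken over about fifteen percent of the charge, up and down.

- the power of [starting material] that the first rate follows, about the charge of the Monday's run; measure it at two percent of starting material made into product (one fixed amount of product, the same in the runs compared)
- the power of [free catalyst] that the first rate follows, about the charge of the Monday's run; measure it at two percent of starting material made into product
- starting material in the Tuesday's run at 160 min, as a share of the starting material charged

Saturday's flask, with Monday's catalyst charge, had made 0.0739 M at 160 min, less than Monday's flask. Over the last interval, its starting material still fell by 0.0141 min⁻¹ in logarithm, against 5.86 × 10⁻⁴ min⁻¹ on Monday. So the catalyst seems to die with the product it makes, not with the clock. Wednesday's flask, charged with 0.0600 M of product, ends at 0.0852 M, beside Monday's 0.0867 M, so added product does not appear to count.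

The rule to try is that product at the stop equals capacity times working catalyst, where working catalyst is the charge less a part lost at the outset. The capacity is reckoned here in two ways.

Early rates: the first reading gives Friday over Monday, in logarithmic fall,

ratio = 2.47

This exceeds the ratio of charges, so Monday's working catalyst is

c(working) = 6.82 × 10⁻⁴ M

capacity = 166

This capacity, the product made per working catalyst before it dies (a turnover number), rests on the first readings of Monday's and Friday's flasks and on Monday's last reading.

Late readings: Friday's logarithmic rate falls from 0.0510 min⁻¹ to 0.0284 min⁻¹. Drawn straight against product, it reaches zero at 0.288 M. The extra catalyst then gives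

capacity = 175

The outset loss cancels here, but both routes use Monday's reading at 160 min and Friday's first reading, so 166 beside 175 is no independent check. This stop also lies beyond Friday's charge, so the line is stretched, and the first value is kept.

Monday's working share gives an order in free catalyst of 1.47. At one amount of product, Monday's first reading against Saturday's third gives an order in starting material of 0.889. If Tuesday's flask loses Monday's amount at the outset, 3.18 × 10⁻⁴ M, its charge barely exceeds that, and 99.7% of its starting material remains.

The forecast gives 0.57, lower than this reckoning, then 1.45 and 99%, reasoning “so almost nothing reacts”.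

The flask gives 0.88, 1.4 and 97.5%.

    free catalyst + starting material ⇌ catalyst-substrate complex (63.60 L mol⁻¹ min⁻¹, 32.82 min⁻¹)
    catalyst-substrate complex → product + free catalyst (45.84 min⁻¹)
    free catalyst + starting material → spent catalyst + starting material (0.2394 L mol⁻¹ min⁻¹)
    free catalyst + impurity → spent catalyst

Tuesday's flask stops through the death of free catalyst on starting material: without that step it keeps 66.9%, not 97.5%. Its product, 0.0147 M, divided by the capacity, means 8.86 × 10⁻⁵ M of working catalyst, and so an outset loss reckoned at 2.41 × 10⁻⁴ M. The capacity applied to the whole catalyst charge leaves 90.9% of the starting material, and Tuesday's flask without the impurity holds 91.5%.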